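**Retrosynthetic overview**
1. Target ⇒ its 21‑fold O‑benzyl ether, opened by one global hydrogenolysis at the end.
2. Upper interflavan bond C4(top)–C8(middle) ⇒ C4–H of the perbenzylated epicatechin gallate (ECG) monomer + C8–H of the perbenzylated ECG‑(4β→8)‑ECG dimer, joined by anodic dehydrogenative C(sp3)–H/C(sp2)–H coupling.
3. Lower interflavan bond C4(middle)–C8(bottom) ⇒ two molecules of the same monomer and the same anodic coupling. This bond is made first.
4. Monomer ⇒ tetra‑O‑benzyl‑(−)‑epicatechin + 3,4,5‑tris(benzyloxy)benzoic acid (esterification) ⇒ (−)‑epicatechin + benzyl bromide.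
5. No ring is built. Nine rings and the six C2/C3 stereocentres arrive in (−)‑epicatechin and the three galloyl rings arrive in the acid. The two C4 centres are set 3,4‑trans by the resident C3 ester.

Assumption: "3,3,3" means 3,3′,3″. The SMILES decodes as ECG‑(4β→8)‑ECG‑(4β→8)‑ECG (every unit 2R,3R, both interflavan bonds 4β). (−)‑Epicatechin and 3,4,5‑tris(benzyloxy)benzoic acid are taken as commercial.

**Route**

Step 1
Reactants: 1, (−)‑epicatechin (2R,3R); 2, benzyl bromide
Product: 3, 5,7,3′,4′‑tetra‑O‑benzyl‑(−)‑epicatechin = (2R,3R)‑5,7‑bis(benzyloxy)‑2‑[3,4‑bis(benzyloxy)phenyl]chroman‑3‑ol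
Conditions: BnBr (4.4 equiv), K2CO3 (5 equiv), degassed DMF, Ar, 0 °C → rt, 24 h
Reagents that add atoms: benzyl bromide, BrCc1ccccc1
Why: Williamson O‑alkylation with a carbonate base benzylates only the four phenols and leaves the secondary 3‑OH free, and with O2 excluded at ≤ rt the 4′‑phenoxide is benzylated before it can open the C ring via a quinone methide and epimerise C2.

Step 2
Reactants: 3, tetra‑O‑benzyl‑(−)‑epicatechin; 4, 3,4,5‑tris(benzyloxy)benzoic acid
Product: 5, hepta‑O‑benzyl‑(−)‑ECG = (2R,3R)‑5,7‑bis(benzyloxy)‑2‑[3,4‑bis(benzyloxy)phenyl]chroman‑3‑yl 3,4,5‑tris(benzyloxy)benzoate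
Conditions: 4 (1.3 equiv), EDC·HCl (1.5 equiv), DMAP (0.5 equiv), CH2Cl2, 0 °C → rt, 16 h
Reagents that add atoms: 3,4,5‑tris(benzyloxy)benzoic acid, O=C(O)c1cc(OCc2ccccc2)c(OCc2ccccc2)c(OCc2ccccc2)c1
Why: Steglich esterification, in which the DMAP acylpyridinium formed from the O‑acylisourea acylates the only free hydroxyl, and C2 and C3 keep their configuration because the C3–O bond is never broken and the conditions are neutral.

Step 3
Reactants: 5 (1.0 equiv, C4–H partner); 5 (3.0 equiv, C8–H partner, excess recovered)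
Product: 7, tetradeca‑O‑benzyl ECG‑(4β→8)‑ECG (both units 2R,3R; new C4 substituent β, trans to the 3‑O‑galloyl), formed through 6, the 4β‑[N‑tosyl‑N‑(diphenylsulfonio)amino] derivative of 5 (BF4− salt, not isolated)
Conditions: (i) DDQ (20 mol %), Ph2S=NTs (2.0 equiv), 2,6‑di‑tert‑butyl‑4‑methylpyridine (1.05 equiv), 4 Å MS, 0.2 M Bu4NBF4/CH2Cl2, divided cell, C felt (+) | Pt (−, TfOH catholyte), +0.8 V vs SCE, 1.6 F/mol (mediator ends as DDQH2), 0 °C; (ii) current off, same anolyte, add 5 (3 equiv) and HFIP (20 vol %), 0 °C → rt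
Reagents that add atoms: none
Why: Proposed new method: anodically recycled DDQ removes the quasi‑axial C4–Hβ of 5 as hydride (the site DDQ attacks in O‑benzylated flavan‑3‑ols, with the anode held below the substrate's own wave so only DDQH− is oxidised); the 2,4,6‑trioxygenated benzylic cation, assisted from the α face by the axial 3‑O‑galloyl carbonyl, is parked by free sulfilimine as cationic 6, whose charge blocks over‑oxidation and shuts down its own C8 nucleophilicity; HFIP (ionising, H‑bonds to the sulfilimine N) then reopens the reservoir so C8 of neutral 5 attacks the β face anti to the 3‑O‑acyl group (SN1 Friedel–Crafts), setting C4 as 4β purely by substrate control with H2 as the only by‑product; the closest known reaction types are sulfilimine "stabilised cation pool" benzylic C–H/aromatic C–H cross‑coupling, quinone‑mediated indirect electrolysis, and the stoichiometric DDQ/alcohol then Lewis‑acid flavan‑4‑yl coupling, none of which has been shown for a flavan C4–H or an interflavan bond.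

Step 4
Reactants: 5 (1.0 equiv, converted in situ to 6); 7 (2.0 equiv, excess recovered)
Product: 8, 21‑fold O‑benzylated ECG‑(4β→8)‑ECG‑(4β→8)‑ECG (all units 2R,3R; both interflavan bonds 4β, 3,4‑trans)
Conditions: (i) as Step 3 (i); (ii) current off, add 7 (2 equiv) and HFIP (20 vol %), 0 °C → rt; SiO2 then preparative GPC
Reagents that add atoms: none
Why: Proposed new method: the same anodic DDQ/sulfilimine generation of 6, but the reservoir is opened in front of dimer 7, whose only accessible doubly O‑activated site is C8 of its upper unit (the lower C8 is substituted and both C6 positions sit between two OBn groups), so β‑face SN1 Friedel–Crafts attack anti to the 3‑O‑galloyl group gives the second 4β→8 bond; cationic 6 cannot self‑condense and excess 7 limits extension of 8 to tetramer; the closest known reaction types are stabilised‑cation‑pool benzylic C–H/aryl C–H cross‑coupling and Lewis‑acid condensation of a monomeric flavan‑4‑yl electrophile with a dimeric procyanidin nucleophile.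

Step 5
Reactants: 8
Product: 9, procyanidin C1 3,3′,3″‑tri‑O‑gallate (target)
Conditions: H2 (1 atm), 20% Pd(OH)2/C, THF/MeOH/H2O (20:1:1), rt, 3–6 h; filter, lyophilise, Sephadex LH‑20
Reagents that add atoms: none
Why: Neutral heterogeneous hydrogenolysis cleaves all 21 aryl benzyl ethers, while the three benzoate esters, the C2–O1 bonds, the acid‑labile interflavan bonds and all eight stereocentres are untouched under these short, acid‑free conditions.

**Compound list**

1 | (−)‑epicatechin | O[C@@H]1Cc2c(O)cc(O)cc2O[C@@H]1c1ccc(O)c(O)c1 | starting material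

2 | benzyl bromide | BrCc1ccccc1 | starting material

3 | 5,7,3′,4′‑tetra‑O‑benzyl‑(−)‑epicatechin | O[C@@H]1Cc2c(OCc9ccccc9)cc(OCc9ccccc9)cc2O[C@@H]1c1ccc(OCc9ccccc9)c(OCc9ccccc9)c1 | intermediate

4 | 3,4,5‑tris(benzyloxy)benzoic acid | O=C(O)c1cc(OCc2ccccc2)c(OCc2ccccc2)c(OCc2ccccc2)c1 | starting material

5 | hepta‑O‑benzyl‑(−)‑ECG | O=C(O[C@@H]1Cc2c(OCc9ccccc9)cc(OCc9ccccc9)cc2O[C@@H]1c1ccc(OCc9ccccc9)c(OCc9ccccc9)c1)c1cc(OCc9ccccc9)c(OCc9ccccc9)c(OCc9ccccc9)c1 | intermediate

6 | 4β‑[N‑tosyl‑N‑(diphenylsulfonio)amino]‑hepta‑O‑benzyl‑ECG tetrafluoroborate | O=C(O[C@@H]1[C@@H](N(S(=O)(=O)c2ccc(C)cc2)[S+](c2ccccc2)c2ccccc2)c2c(OCc9ccccc9)cc(OCc9ccccc9)cc2O[C@@H]1c1ccc(OCc9ccccc9)c(OCc9ccccc9)c1)c1cc(OCc9ccccc9)c(OCc9ccccc9)c(OCc9ccccc9)c1.F[B-](F)(F)F | intermediate (in situ, not isolated)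

7 | tetradeca‑O‑benzyl ECG‑(4β→8)‑ECG | O=C(O[C@@H]1[C@@H](c2c(OCc9ccccc9)cc(OCc9ccccc9)c3c2O[C@H](c2ccc(OCc9ccccc9)c(OCc9ccccc9)c2)[C@H](OC(=O)c2cc(OCc9ccccc9)c(OCc9ccccc9)c(OCc9ccccc9)c2)C3)c2c(OCc9ccccc9)cc(OCc9ccccc9)cc2O[C@@H]1c1ccc(OCc9ccccc9)c(OCc9ccccc9)c1)c1cc(OCc9ccccc9)c(OCc9ccccc9)c(OCc9ccccc9)c1 | intermediate

8 | 21‑O‑benzyl ECG‑(4β→8)‑ECG‑(4β→8)‑ECG | O=C(O[C@@H]1[C@@H](c2c(OCc9ccccc9)cc(OCc9ccccc9)c3c2O[C@H](c2ccc(OCc9ccccc9)c(OCc9ccccc9)c2)[C@H](OC(=O)c2cc(OCc9ccccc9)c(OCc9ccccc9)c(OCc9ccccc9)c2)C3)c2c(OCc9ccccc9)cc(OCc9ccccc9)c([C@H]3c4c(OCc9ccccc9)cc(OCc9ccccc9)cc4O[C@H](c4ccc(OCc9ccccc9)c(OCc9ccccc9)c4)[C@@H]3OC(=O)c3cc(OCc9ccccc9)c(OCc9ccccc9)c(OCc9ccccc9)c3)c2O[C@@H]1c1ccc(OCc9ccccc9)c(OCc9ccccc9)c1)c1cc(OCc9ccccc9)c(OCc9ccccc9)c(OCc9ccccc9)c1 | intermediate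

9 | procyanidin C1 3,3′,3″‑tri‑O‑gallate | O=C(O[C@@H]1[C@@H](c2c(O)cc(O)c3c2O[C@H](c2ccc(O)c(O)c2)[C@H](OC(=O)c2cc(O)c(O)c(O)c2)C3)c2c(O)cc(O)c([C@H]3c4c(O)cc(O)cc4O[C@H](c4ccc(O)c(O)c4)[C@@H]3OC(=O)c3cc(O)c(O)c(O)c3)c2O[C@@H]1c1ccc(O)c(O)c1)c1cc(O)c(O)c(O)c1 | target

**Step count**
Total steps: 5. Longest linear sequence: 5 (1 → 3 → 5 → 7 → 8 → 9). Compound 5 is used three times. Ph2S=NTs and the excess 5 and 7 are recovered.

**Three steps most likely to fail**

1. **Step 4 (proposed new method, hardest case).**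
   - Risks: the upper‑unit C8 of 7 is hindered. Product 8 competes with 7 for the cation and gives tetramer. Minor 4→6 isomers may form. The reservoir may leak during electrolysis.
   - Fallback (known chemistry): a capped leaving‑group strategy. Brominate 5 at C8 with NBS, oxidise with stoichiometric DDQ/2‑ethoxyethanol to the isolable 4β‑(2‑ethoxyethoxy) ether, and condense it with 7 using AgOTf or TMSOTf.
   - The capped electrophile cannot self‑condense or be over‑extended. The C8–Br falls off in the final hydrogenolysis (Et3N added). This adds 2 steps.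

2. **Step 3 (proposed new method).**
   - Risks: hydride abstraction from the 3‑O‑acyl flavan by only 20 mol % DDQ at 0 °C may be slow. Sulfonium 6 may be too crowded to persist, so the cation is intercepted by unoxidised 5 and gives an oligomer mixture. DDQ and the sulfilimine may be incompatible.
   - Fallback (known chemistry): treat 5 with stoichiometric DDQ and 2‑ethoxyethanol, isolate the 4β‑alkoxy ether, then run a TMSOTf‑catalysed condensation with 3–4 equiv of 5 in CH2Cl2 at −78 °C. This is 4β‑selective and adds 1 step.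

3. **Step 1.**
   - Risks: C‑benzylation at C6/C8, air oxidation of the polyphenoxides, and partial C2 epimerisation of the 2,3‑cis flavanol under base.
   - Fallback: enter from (+)‑catechin (2R,3S) instead. Tetra‑O‑benzylate it (robust, crystalline product) and oxidise the 3‑OH to the ketone with Dess–Martin periodinane.
   - Reduce the ketone with L‑Selectride. Hydride arrives anti to the 2‑aryl group and gives the same 2,3‑cis alcohol 3 under substrate control. This adds 2 steps.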